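**Plan**

- Retrosynthesis: the imidazole C4–indole C3 bond is cut first, then the two ring bonds N3–C4 and N1–C5. This leaves 6-bromoindole-3-carboxamidine, a two-carbon glyoxal unit (as its mono-dimethyl acetal) and indole; the amidine goes back through the nitrile to 6-bromoindole.
- Forward: C3 cyanation of 6-bromoindole, nitrile to amidine, then a one-flask cascade. Amidine N plus aldehyde gives an N-amidinyl iminium ion, indole C3 attacks it (the C–C bond), the acetal is unmasked, the imidazole closes and aromatises by loss of methanol.
- Enabling feature: C4 and C5 of the imidazole each carry a ring nitrogen (N3 and N1), so the C4–C5 unit is at the glyoxal oxidation level. C4 can therefore be generated as an electrophilic iminium carbon on the amidine nitrogen, the natural partner for the nucleophilic C3 (enamine β-carbon) of the indole pyrrole ring, while C5 waits as an acetal.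
- Stereochemistry: the target has no stereocentre; the transient centres of the cascade form without control and are erased on aromatisation.

Key step: step 3

Remark: nortopsentin B is achiral, and the 4- and 5-(indol-3-yl) forms of the imidazole are N–H tautomers of one compound, so the structure as drawn is the single species to be made.

**Route**

Step 1
Reactants: 1 6-bromo-1H-indole
Product: 3 6-bromo-1H-indole-3-carbonitrile, via N-chlorosulfonyl carboxamide 2 (not isolated)
Conditions: ClSO2NCO, MeCN, 0 °C; then DMF, 0 °C to rt; ice-water
Reagents that add atoms: chlorosulfonyl isocyanate, O=C=NS(=O)(=O)Cl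
Why: Chlorosulfonyl isocyanate attacks the most nucleophilic position of the indole, C3, to give the N-chlorosulfonyl carboxamide 2, from which DMF removes chlorosulfonic acid to leave the nitrile (CSI cyanation of indoles); the aryl bromide is inert to these conditions.

Step 2
Reactants: 3 6-bromo-1H-indole-3-carbonitrile
Product: 4 6-bromo-1H-indole-3-carboximidamide hydrochloride
Conditions: AlMe3, NH4Cl (5 equiv each), toluene, 0 °C to rt; then 3, 90 °C; SiO2, MeOH–CHCl3
Reagents that add atoms: ammonium chloride, [NH4+].[Cl-]
Why: Garigipati amidine synthesis, in which the Lewis-acidic methylchloroaluminium amide activates the electron-rich nitrile and delivers NH2 to its carbon; the excess reagent covers metalation of the indole N–H, and the C–Br bond should not react with an organoaluminium reagent in the absence of a transition metal.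

Step 3
Reactants: 4 6-bromo-1H-indole-3-carboximidamide hydrochloride, 5 2,2-dimethoxyacetaldehyde (60% aqueous solution), 6 1H-indole
Product: 10 nortopsentin B, via N-amidinyl imine 7 (not isolated), via Mannich adduct 8 (not isolated), via methoxyimidazoline 9 (not isolated)
Conditions: 4 + 5, AcOH, rt; then 6 (1.0 equiv), 40 °C; then 6 M aq. HCl, 70 °C
Reagents that add atoms: none
Why: Proposed new method: the amidine nitrogen of 4 condenses with the aldehyde of 5 to the N-protonated 1,3-diazadiene 7 (an N-amidinyl iminium ion), C3 of indole 6 adds to its CH carbon (aza-Friedel–Crafts/Mannich step) to give 8, and the stronger acid then ionises the acetal to an O-methyl oxocarbenium ion that the second amidine nitrogen captures to give 9, which loses methanol to become the aromatic imidazole. The closest known reaction types are the gramine-type three-component Mannich alkylation of indoles with aldehydes and N–H components (including cyclic amidines such as 2-aminoazoles), the Groebke–Blackburn–Bienaymé cascade (amidine-derived iminium ion, carbon nucleophile, ring closure through the second amidine nitrogen) and the acid cyclisation of N-(2,2-dialkoxyethyl)amidines to imidazoles; what is new is their combination in one flask with an acyclic C-aryl amidine. The imidazole ring closes by 5-exo-trig attack of nitrogen on the oxocarbenium carbon. No stereocentre remains, because the CH(indolyl) centre of 8 and the two centres of 9 form without control and are erased by the elimination. The step needs C–C bond formation at the first carbon before the second is unmasked, which the dimethyl acetal secures because it should survive AcOH at 40 °C next to the amidinium group and blocks the tautomerisation to an imidazol-4-one that a free glyoxal adduct would undergo; it needs attack by 6 alone, which holds because the bromoindole nucleus already carries its substituent at C3 and is deactivated by the amidinium group; and it needs mono-indolylation, which pre-mixing 4 with 5 and using one equivalent of 6 should favour. No metal or reductant is present, so the C6–Br bond is untouched.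

**Compound list**

1 | 6-bromo-1H-indole | Brc1ccc2cc[nH]c2c1 | starting material
2 | 6-bromo-N-(chlorosulfonyl)-1H-indole-3-carboxamide | O=C(NS(=O)(=O)Cl)c1c[nH]c2cc(Br)ccc12 | intermediate
3 | 6-bromo-1H-indole-3-carbonitrile | N#Cc1c[nH]c2cc(Br)ccc12 | intermediate
4 | 6-bromo-1H-indole-3-carboximidamide hydrochloride | Cl.N=C(N)c1c[nH]c2cc(Br)ccc12 | intermediate
5 | 2,2-dimethoxyacetaldehyde | COC(OC)C=O | starting material
6 | 1H-indole | c1ccc2[nH]ccc2c1 | starting material
7 | 6-bromo-N-[(E)-2,2-dimethoxyethylidene]-1H-indole-3-carboximidamide (reacts in its N-protonated form) | COC(OC)/C=N/C(=N)c1c[nH]c2cc(Br)ccc12 | intermediate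
8 | 6-bromo-N-[1-(1H-indol-3-yl)-2,2-dimethoxyethyl]-1H-indole-3-carboximidamide (racemic) | COC(OC)C(NC(=N)c1c[nH]c2cc(Br)ccc12)c1c[nH]c2ccccc12 | intermediate
9 | 2-(6-bromo-1H-indol-3-yl)-5-(1H-indol-3-yl)-4-methoxy-4,5-dihydro-1H-imidazole (mixture of racemic diastereomers) | COC1NC(=NC1c1c[nH]c2ccccc12)c1c[nH]c2cc(Br)ccc12 | intermediate
10 | nortopsentin B, 2-(6-bromo-1H-indol-3-yl)-4-(1H-indol-3-yl)-1H-imidazole | Brc1ccc2c(-c3nc(-c4c[nH]c5ccccc45)c[nH]3)c[nH]c2c1 | target

**Step count**

Total steps: 3. Longest linear sequence: 3 steps (1 → 3 → 4 → 10).

**Steps most likely to fail**

Step 3 (Proposed new method). Several processes could divert the cascade: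
- ionisation of the gramine-type C–N bond of the first adduct, followed by capture of a second indole (double indolylation);
- 2:1 condensation of the amidine with the aldehyde;
- slow acetal ionisation next to the amidinium group, which would leave time for retro-Mannich cleavage.

Fallback by known chemistry, setting out from 6 and using 4: indole 6 is acylated at C3 with chloroacetyl chloride (pyridine, toluene, 60 °C) to give 3-(2-chloroacetyl)-1H-indole F1. F1 is then condensed with amidine 4 (KHCO3, THF–H2O, reflux; amidine/α-haloketone imidazole synthesis). This should give the target directly and comes back to the route at 10.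

Step 2. Addition of the aluminium amide may be sluggish or incomplete, because the nitrile is a vinylogous cyanamide and becomes still less electrophilic once the indole N–H is metalated. Fallback, setting out from 3: hydroxylamine (50% aq., EtOH, reflux) should add to the nitrile to give (Z)-6-bromo-N'-hydroxy-1H-indole-3-carboximidamide F2. O-Acetylation (Ac2O, AcOH, rt) gives the O-acetyl amidoxime F3, which is reduced without isolation at the N–O bond (Zn dust, AcOH, rt; aryl bromide retained). Treatment with HCl in MeOH then gives the hydrochloride, and the sequence comes back to the route at 4.

Step 1. Competing attack of the isocyanate at the indole nitrogen, or stalling at the carboxamide stage if the chlorosulfonyl group hydrolyses before DMF-induced elimination, would lower the throughput. Fallback, setting out from 1: Vilsmeier–Haack formylation (POCl3, DMF, 0 °C to 40 °C; aq. NaOH) should give 6-bromo-1H-indole-3-carbaldehyde F4. Heating F4 with NH2OH·HCl and HCO2Na in HCO2H forms the aldoxime F5, which is dehydrated in the same flask to the nitrile, and the sequence comes back to the route at 3.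

**Further compounds**

F1 | step 3 | 3-(2-chloroacetyl)-1H-indole | O=C(CCl)c1c[nH]c2ccccc12
F2 | step 2 | (Z)-6-bromo-N'-hydroxy-1H-indole-3-carboximidamide | N/C(=N\O)c1c[nH]c2cc(Br)ccc12
F3 | step 2 | (Z)-N'-acetoxy-6-bromo-1H-indole-3-carboximidamide | N/C(=N\OC(C)=O)c1c[nH]c2cc(Br)ccc12
F4 | step 1 | 6-bromo-1H-indole-3-carbaldehyde | O=Cc1c[nH]c2cc(Br)ccc12
F5 | step 1 | (E)-6-bromo-1H-indole-3-carbaldehyde oxime | O/N=C/c1c[nH]c2cc(Br)ccc12
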